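Watch c(second intermediate) at the moments when open intermediate forms, and compare the flasks on that.

| flask | starting material | partner A | partner B | time | remark |
|---|---|---|---|---|---|
| dusk | 0.32 M (fed, over 30 min) | 0.384 M | 0.480 M | 80 min | all else is in the flask from the start; the feed brings no volume worth counting |
| spring | 0.32 M (in portions, 2, over 30 min) | 0.384 M | 0.480 M | 80 min | first portion at the start, last at 30 min |
| winter | 0.32 M | 0.384 M (fed, over 3.0 min) | 0.480 M | 80 min | all else is in the flask from the start; the feed brings no volume worth counting |
| summer | 0.32 M | 0.384 M (fed, over 30 min) | 0.480 M | 80 min | all else is in the flask from the start; the feed brings no volume worth counting |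
| dawn | 0.32 M | 0.384 M | 0.480 M | 80 min | everything together at the start |

    open intermediate + second intermediate → target (k1 = 0.208 M⁻¹ min⁻¹)
    starting material + partner B → open intermediate (k2 = 0.181 M⁻¹ min⁻¹)
    partner B + partner A → second intermediate (k3 = 0.774 M⁻¹ min⁻¹)
    open intermediate → side product (k4 = 0.144 min⁻¹)

- the flask with the highest share of target in target plus side product ("all alike" if they lie within 1.5 percentage points) (dusk / spring / winter / summer / dawn / all alike)
- share of target in target plus side product at the end, dusk
- share of target in target plus side product at the end, spring
- share of target in target plus side product at the end, winter
- share of target in target plus side product at the end, summer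
- share of target in target plus side product at the end, dawn

Open intermediate has two exits, coupling and first-order loss, and its coupling share (a selectivity) at a given moment is the coupling rate over the sum of both rates:

coupling share = coupling constant × c(second intermediate) / (coupling constant × c(second intermediate) + loss constant)

Each second intermediate costs one partner A, whose charge is smaller than that of partner B, so I put the charge of partner A into the formula:

0.208 M⁻¹ min⁻¹ × 0.384 M / (0.208 M⁻¹ min⁻¹ × 0.384 M + 0.144 min⁻¹) = 35.7 %

This is the coupling ceiling, the coupling share with c(second intermediate) at the whole charge of partner A.

Now set dawn beside dusk, which hold the same charges. In dawn the half-life of partner B by its reaction with partner A, as charged, is 2.3 min, and open intermediate starts forming at once, while c(second intermediate) is still climbing. At half the charge of partner A the coupling share is only 21.7 %, so I place dawn between that and the ceiling. Dusk holds the same partner A and partner B from the start and feeds its starting material over 30 min, far longer than that half-life, so I place dusk just under the ceiling.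

Spring, with its first portion at the start, should land between dusk and dawn, and winter just under dawn. In summer, partner B has a half-life of 12.0 min against starting material as charged, and by then the feed has brought 0.154 M of partner A. If that amount stood whole as second intermediate, the coupling share in summer at that moment is 18.2 %, so I put summer last.

The forecast put dusk first at 33.5 %, then spring 32 %, dawn 29 %, winter 28.5 % and summer 15 %, holding that the split of open intermediate between coupling and first-order loss “caps the share near one third”.

The simulation puts dusk first, with dusk 32.9 %, spring 30.3 %, dawn 27.6 %, winter 24.7 % and summer 12.2 %.

At the end of dusk, open intermediate goes to side product 2.0 times as fast as to target, with c(second intermediate) at 0.342 M, which makes the coupling share 33.1 %, below the coupling ceiling of 35.7 %. In the neighbour of dusk with 0.96 M of partner A, partner B is the smaller charge, so the ceiling reckoned on partner B is 40.9 %, and that flask ends with c(second intermediate) at 0.475 M and a share of 39.1 %.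

The rate constants were chosen freely; no experiment stands behind them.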